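The ε-ring is read as a Diels–Alder retron: its C4'=C5' double bond is flanked by the oxygenated C3' and the chain-bearing C6', while C1'(CH3)2–C2'H2 is an isobutene unit. A (1E,3E)-1-acyloxy-3-methyl diene (C3'=C4'–C5'=C6', chiral O-methylmandelate on oxygen, sulfide handle on C7') and 2-methyl-1-nitropropene as isobutene equivalent give, in one cycloaddition, the whole ring with C3' and C6' set cis. Nitro is then excised, and Mitsunobu inversion with myristic acid delivers the 3',6'-trans ester. Julia–Kocienski union with a C30 apo-carotenal carrying the palmitoylated β-ring (from actinol and crocetin dialdehyde) completes the skeleton.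

Key step: step 4

Locants: carotenoid numbering is used for ring atoms (ε-ring: C1' = C(CH3)2, C2' = CH2, C3' = CH–O, C4'=C5'(CH3), C6' = CH bearing chain carbon C7'; β-ring unprimed).

Assumption: the (S)-O-methylmandelate on the diene oxygen is used as a covalently bound resolving group. The route relies on chromatographic separation of the two diastereomeric cis-adducts at the stage of 10, not on the size or sense of the facial bias; if the bias runs the other way, the (R)-acid is the better choice and the chemistry is identical.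

Starting materials 1, 2, 6, 8, 12, 16, 17 and 20 are taken as catalogue compounds.

Step 1
Reactants: 1 (2E)-3-methylpent-2-en-4-yn-1-ol; 2 1-phenyl-1H-tetrazole-5-thiol
Product: 3 5-{[(2E)-3-methylpent-2-en-4-yn-1-yl]sulfanyl}-1-phenyl-1H-tetrazole
Conditions: PPh3, DIAD, THF, 0 °C → rt
Reagents that add atoms: none
Why: Mitsunobu thioetherification, in which the primary allylic alcohol is activated as its oxyphosphonium salt and displaced in SN2 fashion by the acidic thiol, leaving the (E)-alkene and the alkyne untouched and installing at C7' the sulfur handle for the final olefination.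

Step 2
Reactants: 3 5-{[(2E)-3-methylpent-2-en-4-yn-1-yl]sulfanyl}-1-phenyl-1H-tetrazole
Product: 5 potassium trifluoro{(1E,3E)-3-methyl-5-[(1-phenyl-1H-tetrazol-5-yl)sulfanyl]penta-1,3-dien-1-yl}borate, via dienyl pinacol boronate 4 (not isolated)
Conditions: HBpin, Cp2Zr(H)Cl (5 mol %), Et3N (10 mol %), CH2Cl2, rt; then aq. KHF2, MeOH, rt
Reagents that add atoms: pinacolborane CC1(C)OBOC1(C)C; potassium hydrogen difluoride [K+].[F-].F
Why: Zirconocene-hydride-catalysed syn-hydroboration of the terminal alkyne should place boron on the terminal carbon and give only the (1E)-alkenylboronate, the trisubstituted alkene being far less reactive, and fluoride exchange gives the bench-stable trifluoroborate.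

Step 3
Reactants: 5 potassium trifluoro{(1E,3E)-3-methyl-5-[(1-phenyl-1H-tetrazol-5-yl)sulfanyl]penta-1,3-dien-1-yl}borate; 6 (2S)-2-methoxy-2-phenylacetic acid
Product: 7 (1E,3E)-3-methyl-5-[(1-phenyl-1H-tetrazol-5-yl)sulfanyl]penta-1,3-dien-1-yl (2S)-2-methoxy-2-phenylacetate
Conditions: CuBr (10 mol %), DMAP (20 mol %), 4 Å MS, O2 (1 atm), CH2Cl2, rt
Reagents that add atoms: none
Why: Chan–Lam-type copper-catalysed oxidative C–O coupling of an alkenyltrifluoroborate with a carboxylic acid proceeds with retention of alkene geometry, so the (1E,3E)-dienyl ester should form with both terminal substituents in outside positions and with the stereocentre of the acid untouched.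

Step 4
Reactants: 7 (1E,3E)-3-methyl-5-[(1-phenyl-1H-tetrazol-5-yl)sulfanyl]penta-1,3-dien-1-yl (2S)-2-methoxy-2-phenylacetate; 8 2-methyl-1-nitroprop-1-ene
Product: 9 (1R,4S,6S)-3,5,5-trimethyl-6-nitro-4-{[(1-phenyl-1H-tetrazol-5-yl)sulfanyl]methyl}cyclohex-2-en-1-yl (2S)-2-methoxy-2-phenylacetate (endo adduct drawn; its C2' epimer is carried along)
Conditions: 8 (3 equiv), BHT (cat.), CH2Cl2, 12 kbar, 40 °C
Reagents that add atoms: none
Why: Concerted, asynchronous normal-demand [4+2] cycloaddition in which the diene terminus C6' attacks the C(CH3)2 carbon (C1') of the nitroalkene while C3' closes onto the nitro-bearing C2'; the closest known reaction type is the Diels–Alder reaction of 1-acyloxybutadienes with nitroalkenes used as alkene equivalents, here with a trisubstituted nitroalkene, hence the high pressure. The six-membered ε-ring is closed by intermolecular [4+2] cycloaddition, both σ-bonds forming suprafacially on each component. C3' and C6' emerge cis because the oxygen and the CH2S group both occupy outside positions of the (1E,3E)-diene; their absolute sense is biased by the (S)-O-methylmandelate on the diene oxygen and is secured by separating the two diastereomeric cis-adducts after step 5, while the C2' configuration (endo or exo) is irrelevant because C2' becomes CH2. The selectivity needed is regiochemical: the oxygen donor on C3' and the methyl on C5' both place the largest HOMO coefficient on C6', which matches the largest LUMO coefficient on the β-carbon of the nitroalkene, so C6' bonds to C(CH3)2 and C3' to CH(NO2). The nitro group is a traceless activator, which makes the reagent a synthetic equivalent of isobutene with the required orientation.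

Step 5
Reactants: 9 (1R,4S,6S)-3,5,5-trimethyl-6-nitro-4-{[(1-phenyl-1H-tetrazol-5-yl)sulfanyl]methyl}cyclohex-2-en-1-yl (2S)-2-methoxy-2-phenylacetate
Product: 10 (1S,4R)-3,5,5-trimethyl-4-{[(1-phenyl-1H-tetrazol-5-yl)sulfanyl]methyl}cyclohex-2-en-1-yl (2S)-2-methoxy-2-phenylacetate (single diastereomer after chromatography)
Conditions: Bu3SnH (5 equiv), AIBN (portionwise), PhMe, 110 °C; chromatographic removal of the diastereomer from the other diene face
Reagents that add atoms: none
Why: Radical denitration, in which the stannyl radical adds to a nitro oxygen, the C2'–N bond fragments and the secondary C2' radical abstracts hydrogen from the stannane (a β-acyloxy radical does not eliminate), so both C2' epimers should converge on the CH2 compound with C3' and C6' untouched.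

Step 6
Reactants: 10 (1S,4R)-3,5,5-trimethyl-4-{[(1-phenyl-1H-tetrazol-5-yl)sulfanyl]methyl}cyclohex-2-en-1-yl (2S)-2-methoxy-2-phenylacetate
Product: 11 (1S,4R)-3,5,5-trimethyl-4-{[(1-phenyl-1H-tetrazol-5-yl)sulfanyl]methyl}cyclohex-2-en-1-ol
Conditions: K2CO3 (cat.), MeOH, rt
Reagents that add atoms: none
Why: Base-catalysed transesterification cleaves the acyl–oxygen bond only, so the 3',6'-cis allylic alcohol should be released with retention at C3' and the resolving acid is recovered as its methyl ester.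

Step 7
Reactants: 11 (1S,4R)-3,5,5-trimethyl-4-{[(1-phenyl-1H-tetrazol-5-yl)sulfanyl]methyl}cyclohex-2-en-1-ol; 12 tetradecanoic acid
Product: 13 (1R,4R)-3,5,5-trimethyl-4-{[(1-phenyl-1H-tetrazol-5-yl)sulfanyl]methyl}cyclohex-2-en-1-yl tetradecanoate
Conditions: PPh3, DIAD, THF, 0 °C → rt
Reagents that add atoms: none
Why: Mitsunobu esterification displaces the activated C3' oxygen by myristate with SN2 inversion (3'S to 3'R), which should convert the cis relationship from the cycloaddition into the 3',6'-trans relationship of the target while installing the myristate; SN2' attack is disfavoured at the fully substituted C5'.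

Step 8
Reactants: 13 (1R,4R)-3,5,5-trimethyl-4-{[(1-phenyl-1H-tetrazol-5-yl)sulfanyl]methyl}cyclohex-2-en-1-yl tetradecanoate
Product: 15 (1R,4R)-3,5,5-trimethyl-4-{[(1-phenyl-1H-tetrazol-5-yl)sulfonyl]methyl}cyclohex-2-en-1-yl tetradecanoate, via sulfoxide 14 (not isolated)
Conditions: 30% H2O2, (NH4)6Mo7O24·4H2O (10 mol %), EtOH, 0 °C → rt
Reagents that add atoms: hydrogen peroxide OO
Why: Molybdate-catalysed peroxide oxidation is selective for sulfur over an unactivated trisubstituted alkene and over esters, so the sulfide should pass through the sulfoxide to the Julia–Kocienski sulfone without touching C4'=C5'.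

Step 9
Reactants: 16 (4R,6R)-4-hydroxy-2,2,6-trimethylcyclohexan-1-one (actinol); 17 hexadecanoyl chloride
Product: 18 (1R,5R)-3,3,5-trimethyl-4-oxocyclohexyl hexadecanoate
Conditions: pyridine, DMAP (cat.), CH2Cl2, 0 °C → rt
Reagents that add atoms: none
Why: Nucleophilic acyl substitution at the acid chloride acylates the secondary alcohol with retention, fixing the future (3R) centre of the β-ring together with its palmitate.

Step 10
Reactants: 18 (1R,5R)-3,3,5-trimethyl-4-oxocyclohexyl hexadecanoate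
Product: 19 (4R)-4-(hexadecanoyloxy)-2,6,6-trimethylcyclohex-1-en-1-yl trifluoromethanesulfonate
Conditions: Tf2O, 2,6-di-tert-butyl-4-methylpyridine, CH2Cl2, 0 °C → rt
Reagents that add atoms: trifluoromethanesulfonic anhydride O=S(=O)(OS(=O)(=O)C(F)(F)F)C(F)(F)F
Why: O-Triflation of the ketone followed by loss of the only α-hydrogen (at the methyl-bearing carbon) with a hindered, non-nucleophilic pyridine base can give only the tetrasubstituted enol triflate, which is the C5=C6 double bond of the β-ring, and the ester is spared because no strong base is used.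

Step 11
Reactants: 20 (2E,4E,6E,8E,10E,12E,14E)-2,6,11,15-tetramethylhexadeca-2,4,6,8,10,12,14-heptaenedial (crocetin dialdehyde)
Product: 21 (2E,4E,6E,8E,10E,12E,14E,16E)-2,6,11,15-tetramethyl-17-(4,4,5,5-tetramethyl-1,3,2-dioxaborolan-2-yl)heptadeca-2,4,6,8,10,12,14,16-octaenal
Conditions: Cl2CHBpin (1 equiv), CrCl2 (6 equiv), LiI, THF, rt; 20 in threefold excess, recovered
Reagents that add atoms: 2-(dichloromethyl)-4,4,5,5-tetramethyl-1,3,2-dioxaborolane ClC(Cl)B1OC(C)(C)C(C)(C)O1
Why: Takai–Utimoto boryl-olefination, in which the geminal dichromium species formed from the dichloromethylboronate adds to one aldehyde and eliminates to the (E)-alkenylboronate (the future C7=C8 bond), with the excess of the symmetrical dialdehyde ensuring reaction at one end only.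

Step 12
Reactants: 21 (2E,4E,6E,8E,10E,12E,14E,16E)-2,6,11,15-tetramethyl-17-(4,4,5,5-tetramethyl-1,3,2-dioxaborolan-2-yl)heptadeca-2,4,6,8,10,12,14,16-octaenal; 19 (4R)-4-(hexadecanoyloxy)-2,6,6-trimethylcyclohex-1-en-1-yl trifluoromethanesulfonate
Product: 22 (3R)-3-(hexadecanoyloxy)-8'-apo-β-caroten-8'-al
Conditions: Pd(PPh3)4 (10 mol %), TlOEt, THF/H2O, rt, dark
Reagents that add atoms: none
Why: Suzuki–Miyaura coupling forms the C6–C7 bond with retention of both alkene geometries, the thallium base accelerating transmetalation so that coupling of the hindered enol triflate should outrun protodeboronation of the polyenyl boronate, while the aldehyde and the homoallylic palmitate are inert.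

Step 13
Reactants: 15 (1R,4R)-3,5,5-trimethyl-4-{[(1-phenyl-1H-tetrazol-5-yl)sulfonyl]methyl}cyclohex-2-en-1-yl tetradecanoate; 22 (3R)-3-(hexadecanoyloxy)-8'-apo-β-caroten-8'-al
Product: 23 (3R,3'R,6'R)-β,ε-carotene-3,3'-diol 3-hexadecanoate 3'-tetradecanoate (target)
Conditions: KN(SiMe3)2 (1.05 equiv), DME, −60 °C → rt, dark
Reagents that add atoms: none
Why: Julia–Kocienski olefination (addition of the sulfonyl carbanion to the aldehyde, Smiles rearrangement, loss of SO2 and tetrazolone) should give the (E)-C7'=C8' alkene from the β-branched sulfone without touching C6' or the esters at low temperature, and it is placed last so that the allylic myristate never meets palladium.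

Compound list
1 | (2E)-3-methylpent-2-en-4-yn-1-ol | C#C/C(C)=C/CO | starting material
2 | 1-phenyl-1H-tetrazole-5-thiol | Sc1nnnn1-c1ccccc1 | starting material
3 | 5-{[(2E)-3-methylpent-2-en-4-yn-1-yl]sulfanyl}-1-phenyl-1H-tetrazole | C#C/C(C)=C/CSc1nnnn1-c1ccccc1 | intermediate
4 | 5-{[(2E,4E)-3-methyl-5-(4,4,5,5-tetramethyl-1,3,2-dioxaborolan-2-yl)penta-2,4-dien-1-yl]sulfanyl}-1-phenyl-1H-tetrazole | CC1(C)OB(/C=C/C(C)=C/CSc2nnnn2-c2ccccc2)OC1(C)C | intermediate (not isolated)
5 | potassium trifluoro{(1E,3E)-3-methyl-5-[(1-phenyl-1H-tetrazol-5-yl)sulfanyl]penta-1,3-dien-1-yl}borate | [K+].F[B-](F)(F)/C=C/C(C)=C/CSc1nnnn1-c1ccccc1 | intermediate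
6 | (2S)-2-methoxy-2-phenylacetic acid | CO[C@H](C(=O)O)c1ccccc1 | starting material
7 | (1E,3E)-3-methyl-5-[(1-phenyl-1H-tetrazol-5-yl)sulfanyl]penta-1,3-dien-1-yl (2S)-2-methoxy-2-phenylacetate | CO[C@H](C(=O)O/C=C/C(C)=C/CSc1nnnn1-c1ccccc1)c1ccccc1 | intermediate
8 | 2-methyl-1-nitroprop-1-ene | CC(C)=C[N+](=O)[O-] | starting material
9 | (1R,4S,6S)-3,5,5-trimethyl-6-nitro-4-{[(1-phenyl-1H-tetrazol-5-yl)sulfanyl]methyl}cyclohex-2-en-1-yl (2S)-2-methoxy-2-phenylacetate (3'-O, 2'-NO2 and 6'-CH2S all cis; endo epimer drawn) | c1ccccc1-n1nnnc1SC[C@H]2C(C)=C[C@@H](OC(=O)[C@@H](OC)c3ccccc3)[C@@H]([N+](=O)[O-])C2(C)C | intermediate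
10 | (1S,4R)-3,5,5-trimethyl-4-{[(1-phenyl-1H-tetrazol-5-yl)sulfanyl]methyl}cyclohex-2-en-1-yl (2S)-2-methoxy-2-phenylacetate (3',6'-cis) | c1ccccc1-n1nnnc1SC[C@H]2C(C)=C[C@@H](OC(=O)[C@@H](OC)c3ccccc3)CC2(C)C | intermediate
11 | (1S,4R)-3,5,5-trimethyl-4-{[(1-phenyl-1H-tetrazol-5-yl)sulfanyl]methyl}cyclohex-2-en-1-ol (3',6'-cis) | c1ccccc1-n1nnnc1SC[C@H]2C(C)=C[C@@H](O)CC2(C)C | intermediate
12 | tetradecanoic acid (myristic acid) | CCCCCCCCCCCCCC(=O)O | starting material
13 | (1R,4R)-3,5,5-trimethyl-4-{[(1-phenyl-1H-tetrazol-5-yl)sulfanyl]methyl}cyclohex-2-en-1-yl tetradecanoate (3',6'-trans) | c1ccccc1-n1nnnc1SC[C@H]2C(C)=C[C@H](OC(=O)CCCCCCCCCCCCC)CC2(C)C | intermediate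
14 | (1R,4R)-3,5,5-trimethyl-4-{[(1-phenyl-1H-tetrazol-5-yl)sulfinyl]methyl}cyclohex-2-en-1-yl tetradecanoate (both sulfur epimers) | c1ccccc1-n1nnnc1S(=O)C[C@H]2C(C)=C[C@H](OC(=O)CCCCCCCCCCCCC)CC2(C)C | intermediate (not isolated)
15 | (1R,4R)-3,5,5-trimethyl-4-{[(1-phenyl-1H-tetrazol-5-yl)sulfonyl]methyl}cyclohex-2-en-1-yl tetradecanoate | c1ccccc1-n1nnnc1S(=O)(=O)C[C@H]2C(C)=C[C@H](OC(=O)CCCCCCCCCCCCC)CC2(C)C | intermediate
16 | (4R,6R)-4-hydroxy-2,2,6-trimethylcyclohexan-1-one (actinol) | O[C@@H]1C[C@@H](C)C(=O)C(C)(C)C1 | starting material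
17 | hexadecanoyl chloride (palmitoyl chloride) | CCCCCCCCCCCCCCCC(=O)Cl | starting material
18 | (1R,5R)-3,3,5-trimethyl-4-oxocyclohexyl hexadecanoate | CCCCCCCCCCCCCCCC(=O)O[C@@H]1C[C@@H](C)C(=O)C(C)(C)C1 | intermediate
19 | (4R)-4-(hexadecanoyloxy)-2,6,6-trimethylcyclohex-1-en-1-yl trifluoromethanesulfonate | CCCCCCCCCCCCCCCC(=O)O[C@@H]1CC(C)=C(OS(=O)(=O)C(F)(F)F)C(C)(C)C1 | intermediate
20 | (2E,4E,6E,8E,10E,12E,14E)-2,6,11,15-tetramethylhexadeca-2,4,6,8,10,12,14-heptaenedial (crocetin dialdehyde) | O=C/C(C)=C/C=C/C(C)=C/C=C/C=C(C)/C=C/C=C(C)/C=O | starting material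
21 | (2E,4E,6E,8E,10E,12E,14E,16E)-2,6,11,15-tetramethyl-17-(4,4,5,5-tetramethyl-1,3,2-dioxaborolan-2-yl)heptadeca-2,4,6,8,10,12,14,16-octaenal | CC1(C)OB(/C=C/C(C)=C/C=C/C(C)=C/C=C/C=C(C)/C=C/C=C(C)/C=O)OC1(C)C | intermediate
22 | (3R)-3-(hexadecanoyloxy)-8'-apo-β-caroten-8'-al | CCCCCCCCCCCCCCCC(=O)O[C@@H]1CC(C)=C(/C=C/C(C)=C/C=C/C(C)=C/C=C/C=C(C)/C=C/C=C(C)/C=O)C(C)(C)C1 | intermediate
23 | (3R,3'R,6'R)-β,ε-carotene-3,3'-diol 3-hexadecanoate 3'-tetradecanoate (lutein 3-O-palmitate 3'-O-myristate) | CCCCCCCCCCCCCCCC(=O)O[C@@H]1CC(C)=C(/C=C/C(C)=C/C=C/C(C)=C/C=C/C=C(C)/C=C/C=C(C)/C=C/[C@H]2C(C)=C[C@H](OC(=O)CCCCCCCCCCCCC)CC2(C)C)C(C)(C)C1 | target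

Total step count: 13 steps.
Longest linear sequence: 9 steps (steps 1–8, then step 13).

Steps most likely to fail

1. Step 4. The cycloaddition may stall because both partners are hindered and the dienyl ester is only a moderate donor; under forcing conditions the nitroalkene may instead add as a heterodiene across the enol-ester double bond, or polymerise. The fallback sets out from 3 and comes back at 10, and it also bypasses steps 2 and 3. Hydroboration of the alkyne in 3 with dicyclohexylborane and buffered oxidation would give (3E)-3-methyl-5-[(1-phenyl-1H-tetrazol-5-yl)sulfanyl]pent-3-enal F1. TBSOTf/Et3N should convert it into the far more electron-rich silyl dienol ether 5-{[(2E,4E)-5-(tert-butyldimethylsilyloxy)-3-methylpenta-2,4-dien-1-yl]sulfanyl}-1-phenyl-1H-tetrazole F2 (any 1Z isomer is unreactive as a diene). F2 should add 8 at ambient pressure (PhMe, 60 °C) to give the racemic 3',6'-cis adduct 5-({[4-(tert-butyldimethylsilyloxy)-2,6,6-trimethyl-5-nitrocyclohex-2-en-1-yl]methyl}sulfanyl)-1-phenyl-1H-tetrazole F3. Bu3SnH/AIBN then gives the denitrated silyl ether 5-({[4-(tert-butyldimethylsilyloxy)-2,6,6-trimethylcyclohex-2-en-1-yl]methyl}sulfanyl)-1-phenyl-1H-tetrazole F4, and Bu4NF/AcOH frees the racemic cis-3,5,5-trimethyl-4-{[(1-phenyl-1H-tetrazol-5-yl)sulfanyl]methyl}cyclohex-2-en-1-ol F5. Esterification with 6 (DCC, DMAP) and chromatographic separation of the two diastereomeric esters returns to 10.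

2. Step 5. Fragmentation of the stannyloxy nitroxyl radical at an unactivated secondary carbon is slow, so the chain may not propagate and thermal loss of the allylic ester can take over. The fallback sets out from 7 and comes back at 10 by changing the isobutene equivalent to 3-methylbut-2-enal. A Me2AlCl-promoted Diels–Alder reaction with 7 (CH2Cl2, −40 °C; same orientation, formyl on C2') would give 6-formyl-3,5,5-trimethyl-4-{[(1-phenyl-1H-tetrazol-5-yl)sulfanyl]methyl}cyclohex-2-en-1-yl (2S)-2-methoxy-2-phenylacetate F6. Pinnick oxidation (NaClO2, NaH2PO4, excess 2-methylbut-2-ene to spare the sulfide) gives 6-{[(2S)-2-methoxy-2-phenylacetyl]oxy}-2,2,4-trimethyl-3-{[(1-phenyl-1H-tetrazol-5-yl)sulfanyl]methyl}cyclohex-4-ene-1-carboxylic acid F7. Oxalyl chloride followed by sodium 2-thioxopyridin-1(2H)-olate forms its 2-thioxopyridin-1(2H)-yl ester F8, and Barton decarboxylation in the same flask (hν, t-BuSH) removes the carboxyl carbon. Separation of the diastereomers returns to 10.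

3. Step 12. Oxidative addition into the tetrasubstituted enol triflate and transmetalation may be slower than protodeboronation and geometric isomerisation of the heptaenyl boronate. The fallback sets out from 19 (with 20) and comes back at 22, making steps 11 and 12 unnecessary. Stille coupling of 19 with (tributylstannyl)methanol (Pd(PPh3)4, LiCl, 1,4-dioxane, 100 °C) would give (1R)-4-(hydroxymethyl)-3,5,5-trimethylcyclohex-3-en-1-yl hexadecanoate F9. PPh3·HBr in MeOH converts it into {[(4R)-4-(hexadecanoyloxy)-2,6,6-trimethylcyclohex-1-en-1-yl]methyl}triphenylphosphonium bromide F10. Wittig reaction of its ylide (NaN(SiMe3)2, THF, −78 °C) with an excess of 20, followed by iodine-catalysed equilibration of any 7Z isomer, should give 22.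

Further compounds
F1 | step 4 | (3E)-3-methyl-5-[(1-phenyl-1H-tetrazol-5-yl)sulfanyl]pent-3-enal | O=CC/C(C)=C/CSc1nnnn1-c1ccccc1
F2 | step 4 | 5-{[(2E,4E)-5-(tert-butyldimethylsilyloxy)-3-methylpenta-2,4-dien-1-yl]sulfanyl}-1-phenyl-1H-tetrazole | CC(C)(C)[Si](C)(C)O/C=C/C(C)=C/CSc1nnnn1-c1ccccc1
F3 | step 4 | 5-({[4-(tert-butyldimethylsilyloxy)-2,6,6-trimethyl-5-nitrocyclohex-2-en-1-yl]methyl}sulfanyl)-1-phenyl-1H-tetrazole (3',6'-cis; racemate, one enantiomer drawn) | c1ccccc1-n1nnnc1SC[C@H]2C(C)=C[C@@H](O[Si](C)(C)C(C)(C)C)[C@@H]([N+](=O)[O-])C2(C)C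
F4 | step 4 | 5-({[4-(tert-butyldimethylsilyloxy)-2,6,6-trimethylcyclohex-2-en-1-yl]methyl}sulfanyl)-1-phenyl-1H-tetrazole (3',6'-cis; racemate, one enantiomer drawn) | c1ccccc1-n1nnnc1SC[C@H]2C(C)=C[C@@H](O[Si](C)(C)C(C)(C)C)CC2(C)C
F5 | step 4 | cis-3,5,5-trimethyl-4-{[(1-phenyl-1H-tetrazol-5-yl)sulfanyl]methyl}cyclohex-2-en-1-ol (racemate, both enantiomers written) | c1ccccc1-n1nnnc1SC[C@H]2C(C)=C[C@@H](O)CC2(C)C.c1ccccc1-n1nnnc1SC[C@@H]2C(C)=C[C@H](O)CC2(C)C
F6 | step 5 | 6-formyl-3,5,5-trimethyl-4-{[(1-phenyl-1H-tetrazol-5-yl)sulfanyl]methyl}cyclohex-2-en-1-yl (2S)-2-methoxy-2-phenylacetate (3',6'-cis; C2' epimers) | c1ccccc1-n1nnnc1SC[C@H]2C(C)=C[C@@H](OC(=O)[C@@H](OC)c3ccccc3)C(C=O)C2(C)C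
F7 | step 5 | 6-{[(2S)-2-methoxy-2-phenylacetyl]oxy}-2,2,4-trimethyl-3-{[(1-phenyl-1H-tetrazol-5-yl)sulfanyl]methyl}cyclohex-4-ene-1-carboxylic acid (3',6'-cis; C2' epimers) | c1ccccc1-n1nnnc1SC[C@H]2C(C)=C[C@@H](OC(=O)[C@@H](OC)c3ccccc3)C(C(=O)O)C2(C)C
F8 | step 5 | 2-thioxopyridin-1(2H)-yl ester of F7 (Barton ester, not isolated) | c1ccccc1-n1nnnc1SC[C@H]2C(C)=C[C@@H](OC(=O)[C@@H](OC)c3ccccc3)C(C(=O)On3ccccc3=S)C2(C)C
F9 | step 12 | (1R)-4-(hydroxymethyl)-3,5,5-trimethylcyclohex-3-en-1-yl hexadecanoate | CCCCCCCCCCCCCCCC(=O)O[C@@H]1CC(C)=C(CO)C(C)(C)C1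
F10 | step 12 | {[(4R)-4-(hexadecanoyloxy)-2,6,6-trimethylcyclohex-1-en-1-yl]methyl}triphenylphosphonium bromide | CCCCCCCCCCCCCCCC(=O)O[C@@H]1CC(C)=C(C[P+](c2ccccc2)(c2ccccc2)c2ccccc2)C(C)(C)C1.[Br-]
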